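The flavone is disconnected at the C4 carbonyl of ring C, which lies between C4a of ring A and C3. C4 is supplied as carbon monoxide, C2, C3 and ring B as 4-ethynylanisole, and ring A as an iodophenol whose iodine marks C4a, the only ring A carbon without oxygen, next to the free phenol that becomes O1. One palladium-catalysed carbonylative alkynylation–cyclisation forms C4a–C4, C4–C3 and O1–C2 and closes ring C. The precursor, 3-(benzyloxy)-2-iodo-4,5,6-trimethoxyphenol, is built from 1,2,3-trimethoxybenzene by introducing the two flanking oxygens one after the other, so they are differentiated without statistical protection. C3 hydroxylation and debenzylation finish the target.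

Key step: step 6

Remark on the chemistry: the target and all isolated compounds are achiral; the only stereogenic species on the route, epoxide 17, is racemic and is consumed in the flask.

Step 1
Reactants: 1 1,2,3-trimethoxybenzene
Product: 2 1,5-dibromo-2,3,4-trimethoxybenzene
Conditions: NBS (2.2 equiv), MeCN, rt → 50 °C
Reagents that add atoms: N-bromosuccinimide, O=C1CCC(=O)N1Br
Why: Electrophilic aromatic bromination should take place twice, at C4 and then C6, because each of these positions is ortho to one outer methoxy group and para to the other, while C5 is activated only by the twisted central methoxy group and is left as the single ring C–H between the two bromines.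

Step 2
Reactants: 2 1,5-dibromo-2,3,4-trimethoxybenzene
Product: 5 5-bromo-2,3,4-trimethoxyphenol, via aryllithium 3 (not isolated), via arylboronate 4 (not isolated)
Conditions: n-BuLi (1.05 equiv), THF, −78 °C; B(OMe)3, −78 °C → rt; AcOH, 30% aq. H2O2, 0 °C → rt
Reagents that add atoms: hydrogen peroxide, OO
Why: Bromine–lithium exchange with one equivalent of n-BuLi at −78 °C should stop at the monolithio stage, since an aryllithium does not undergo a second exchange under these conditions, and borylation followed by peroxide-induced 1,2-aryl shift from boron to oxygen (lithiation–borylation–oxidation) turns that carbon into the phenol while the second bromine is kept for step 4.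

Step 3
Reactants: 5 5-bromo-2,3,4-trimethoxyphenol; 6 benzyl bromide
Product: 7 1-(benzyloxy)-5-bromo-2,3,4-trimethoxybenzene
Conditions: BnBr (1.2 equiv), K2CO3, DMF, rt
Reagents that add atoms: benzyl bromide (6), BrCc1ccccc1
Why: Williamson ether synthesis on the single phenoxide with a reactive benzylic bromide should be clean, and it fixes which flanking oxygen is masked (the future 5-OH) before the second one is introduced.

Step 4
Reactants: 7 1-(benzyloxy)-5-bromo-2,3,4-trimethoxybenzene
Product: 10 5-(benzyloxy)-2,3,4-trimethoxyphenol, via aryllithium 8 (not isolated), via arylboronate 9 (not isolated)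
Conditions: n-BuLi (1.05 equiv), THF, −78 °C; B(OMe)3, −78 °C → rt; AcOH, 30% aq. H2O2, 0 °C → rt
Reagents that add atoms: hydrogen peroxide, OO
Why: The same lithiation–borylation–oxidation sequence replaces the remaining bromine by OH, because exchange at C–Br is far faster at −78 °C than deprotonation of the benzylic CH2 and the benzyl and methyl ethers are inert to AcOH/H2O2.

Step 5
Reactants: 10 5-(benzyloxy)-2,3,4-trimethoxyphenol
Product: 11 3-(benzyloxy)-2-iodo-4,5,6-trimethoxyphenol
Conditions: NIS (1.05 equiv), MeCN, 0 °C, dark
Reagents that add atoms: N-iodosuccinimide, O=C1CCC(=O)N1I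
Why: Electrophilic aromatic iodination can only occur at the one unsubstituted ring carbon, which is ortho to the free OH and strongly activated, while the unactivated benzyl ring does not react with NIS at 0 °C.

Step 6
Reactants: 11 3-(benzyloxy)-2-iodo-4,5,6-trimethoxyphenol; 12 4-ethynylanisole; 13 carbon monoxide
Product: 16 5-(benzyloxy)-6,7,8-trimethoxy-2-(4-methoxyphenyl)-4H-chromen-4-one, via ynone 14 (not isolated), via enaminone 15 (not isolated)
Conditions: PdCl2(PPh3)2 (5 mol %), 12 (1.5 equiv), CO (10 bar), Et2NH, 90 °C
Reagents that add atoms: carbon monoxide (13), [C-]#[O+]; 4-ethynylanisole (12), COc1ccc(C#C)cc1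
Why: PdCl2(PPh3)2 is reduced in the flask to zerovalent palladium, which adds oxidatively to the C–I bond of 11; migratory insertion of CO gives an aroylpalladium iodide, the amine-deprotonated alkyne 12 displaces iodide, and reductive elimination releases ynone 14. Diethylamine then adds in conjugate fashion to 14 to give enaminone 15, whose phenol oxygen attacks C2 and expels the amine to give 16. The closest known reaction type is the palladium-catalysed carbonylative Sonogashira coupling–cyclisation of ortho-iodophenols with terminal alkynes in a secondary amine. Ring C closes by a 6-endo-trig addition–elimination at C2 of the enaminone (overall a 6-endo-dig hydroalkoxylation of the ynone), and no stereocentre is formed. The step needs CO insertion to precede alkynylation and six-membered to beat five-membered closure: CO pressure, the electron-rich migrating aryl group and the absence of a copper co-catalyst favour the acyl pathway, and the amine adduct leaves C2 as the only electrophilic carbon, so aurone formation through attack at C3 is excluded. Regiochemistry is fixed by the substrate, because iodine sits on the only unoxygenated ring carbon and only one of its two oxygen neighbours is a free phenol.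

Step 7
Reactants: 16 5-(benzyloxy)-6,7,8-trimethoxy-2-(4-methoxyphenyl)-4H-chromen-4-one
Product: 18 5-(benzyloxy)-3-hydroxy-6,7,8-trimethoxy-2-(4-methoxyphenyl)-4H-chromen-4-one, via epoxide 17 (not isolated)
Conditions: DMDO (ca. 0.07 M in acetone, 3 equiv), CH2Cl2, 0 °C → rt; evaporate; p-TsOH·H2O (10 mol %), CH2Cl2, rt
Reagents that add atoms: dimethyldioxirane, CC1(C)OO1
Why: Dioxirane epoxidation of the enol-ether-like C2=C3 bond should give the racemic cis-fused epoxide by concerted syn oxygen transfer, and acid then opens it at C2 (benzylic, oxygen-stabilised cation) with loss of the C3 proton to give the 3-hydroxyflavone (epoxidation followed by acid-catalysed epoxide isomerisation), the benzyl ether keeping the C5 oxygen from being oxidised as a free phenol.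

Step 8
Reactants: 18 5-(benzyloxy)-3-hydroxy-6,7,8-trimethoxy-2-(4-methoxyphenyl)-4H-chromen-4-one
Product: 19 3,5-dihydroxy-6,7,8-trimethoxy-2-(4-methoxyphenyl)-4H-chromen-4-one
Conditions: H2 (1 atm), 10% Pd/C, EtOAc–MeOH, rt
Reagents that add atoms: none
Why: Catalytic hydrogenolysis should cleave the benzylic C–O bond of the aryl benzyl ether while the methyl ethers and the C2=C3 bond of the chromone, part of a vinylogous ester, are left untouched.

Compound list
1 | 1,2,3-trimethoxybenzene | COc1cccc(OC)c1OC | starting material
2 | 1,5-dibromo-2,3,4-trimethoxybenzene | COc1c(Br)cc(Br)c(OC)c1OC | intermediate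
3 | (5-bromo-2,3,4-trimethoxyphenyl)lithium | [Li]c1cc(Br)c(OC)c(OC)c1OC | intermediate
4 | dimethyl (5-bromo-2,3,4-trimethoxyphenyl)boronate | COB(OC)c1cc(Br)c(OC)c(OC)c1OC | intermediate
5 | 5-bromo-2,3,4-trimethoxyphenol | COc1c(O)cc(Br)c(OC)c1OC | intermediate
6 | benzyl bromide | BrCc1ccccc1 | starting material
7 | 1-(benzyloxy)-5-bromo-2,3,4-trimethoxybenzene | COc1c(OCc2ccccc2)cc(Br)c(OC)c1OC | intermediate
8 | [5-(benzyloxy)-2,3,4-trimethoxyphenyl]lithium | [Li]c1cc(OCc2ccccc2)c(OC)c(OC)c1OC | intermediate
9 | dimethyl [5-(benzyloxy)-2,3,4-trimethoxyphenyl]boronate | COB(OC)c1cc(OCc2ccccc2)c(OC)c(OC)c1OC | intermediate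
10 | 5-(benzyloxy)-2,3,4-trimethoxyphenol | COc1c(O)cc(OCc2ccccc2)c(OC)c1OC | intermediate
11 | 3-(benzyloxy)-2-iodo-4,5,6-trimethoxyphenol | COc1c(O)c(I)c(OCc2ccccc2)c(OC)c1OC | intermediate
12 | 4-ethynylanisole | COc1ccc(C#C)cc1 | starting material
13 | carbon monoxide | [C-]#[O+] | starting material
14 | 1-[2-(benzyloxy)-6-hydroxy-3,4,5-trimethoxyphenyl]-3-(4-methoxyphenyl)prop-2-yn-1-one | COc1ccc(cc1)C#CC(=O)c1c(O)c(OC)c(OC)c(OC)c1OCc1ccccc1 | intermediate
15 | (E)-1-[2-(benzyloxy)-6-hydroxy-3,4,5-trimethoxyphenyl]-3-(diethylamino)-3-(4-methoxyphenyl)prop-2-en-1-one | CCN(CC)/C(c1ccc(OC)cc1)=C/C(=O)c1c(O)c(OC)c(OC)c(OC)c1OCc1ccccc1 | intermediate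
16 | 5-(benzyloxy)-6,7,8-trimethoxy-2-(4-methoxyphenyl)-4H-chromen-4-one | COc1ccc(-c2cc(=O)c3c(OCc4ccccc4)c(OC)c(OC)c(OC)c3o2)cc1 | intermediate
17 | rac-5-(benzyloxy)-2,3-epoxy-6,7,8-trimethoxy-2-(4-methoxyphenyl)-2,3-dihydro-4H-chromen-4-one (oxirane cis-fused across C2–C3, aryl at C2 and H at C3 on the same face; one enantiomer drawn) | O=C1c2c(OCc3ccccc3)c(OC)c(OC)c(OC)c2O[C@@]2(c3ccc(OC)cc3)O[C@@H]12 | intermediate
18 | 5-(benzyloxy)-3-hydroxy-6,7,8-trimethoxy-2-(4-methoxyphenyl)-4H-chromen-4-one | COc1ccc(-c2oc3c(OC)c(OC)c(OC)c(OCc4ccccc4)c3c(=O)c2O)cc1 | intermediate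
19 | 3,5-dihydroxy-6,7,8-trimethoxy-2-(4-methoxyphenyl)-4H-chromen-4-one (3,5-dihydroxy-6,7,8,4'-tetramethoxyflavone) | COc1ccc(-c2oc3c(OC)c(OC)c(OC)c(O)c3c(=O)c2O)cc1 | target

Total step count: 8
Longest linear sequence: 8 steps (1 → 19); compounds 6, 12 and 13 are purchased.

Steps most likely to fail

1. Step 6 (key step). The arylpalladium intermediate may be alkynylated before CO has inserted, which leads on to a benzofuran. The aroylpalladium intermediate may instead be captured by diethylamine, or oxidative addition at the C–I bond flanked by two oxygen substituents may be slow. The fallback sets out from 10 and returns to the route at 16; it brings in C4 as a formyl carbon instead of CO. ortho-Formylation of 10 with MgCl2, Et3N and paraformaldehyde in MeCN at reflux (Casnati–Skattebøl reaction) should give 2-(benzyloxy)-6-hydroxy-3,4,5-trimethoxybenzaldehyde F1 at the only free ring position. Lithium (4-methoxyphenyl)acetylide F2, made from 12 and n-BuLi and used in excess (THF, −78 → 0 °C, aqueous NH4Cl quench), should add to the aldehyde to give racemic 3-(benzyloxy)-2-[1-hydroxy-3-(4-methoxyphenyl)prop-2-yn-1-yl]-4,5,6-trimethoxyphenol F3. MnO2 in CH2Cl2 should oxidise the propargylic alcohol to ynone 14, here isolated, and Et2NH in EtOH at reflux should close ring C through enaminone 15 to 16.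

2. Step 7. Epoxidation of the vinylogous-ester double bond may be slow enough that oxidation of the benzylic C–H bonds or of the electron-rich aryl rings competes, or the epoxide may isomerise incompletely. The fallback sets out from 16 and returns at 18; it hydroxylates C3 through a carbanion instead of an epoxide. Deprotonation of C3–H with LiN(iPr)2 (THF, −78 °C) should give [5-(benzyloxy)-6,7,8-trimethoxy-2-(4-methoxyphenyl)-4-oxo-4H-chromen-3-yl]lithium F4. B(OMe)3 should convert it into dimethyl [5-(benzyloxy)-6,7,8-trimethoxy-2-(4-methoxyphenyl)-4-oxo-4H-chromen-3-yl]boronate F5, and AcOH with 30% aq. H2O2 should oxidise the C–B bond to give 18.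

3. Step 2. The two bromines may not be discriminated fully (double exchange), or the proton between them may be transferred to the aryllithium, giving mixtures. The fallback sets out from 2 and returns at 10; it installs both oxygens at once and differentiates them afterwards. Palladium-catalysed hydroxylation (Pd2(dba)3, tBuXPhos, KOH, dioxane–water, 100 °C) should replace both bromines to give 4,5,6-trimethoxybenzene-1,3-diol F6. Alkylation with one equivalent of 6 (K2CO3, acetone) should then give 10 after separation from unreacted and doubly alkylated material. Steps 3 and 4 are then skipped.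

Further compounds
F1 | step 6 | 2-(benzyloxy)-6-hydroxy-3,4,5-trimethoxybenzaldehyde | O=Cc1c(O)c(OC)c(OC)c(OC)c1OCc1ccccc1
F2 | step 6 | lithium (4-methoxyphenyl)acetylide | [Li]C#Cc1ccc(OC)cc1
F3 | step 6 | rac-3-(benzyloxy)-2-[1-hydroxy-3-(4-methoxyphenyl)prop-2-yn-1-yl]-4,5,6-trimethoxyphenol | COc1ccc(cc1)C#CC(O)c1c(O)c(OC)c(OC)c(OC)c1OCc1ccccc1
F4 | step 7 | [5-(benzyloxy)-6,7,8-trimethoxy-2-(4-methoxyphenyl)-4-oxo-4H-chromen-3-yl]lithium | [Li]c1c(-c2ccc(OC)cc2)oc2c(OC)c(OC)c(OC)c(OCc3ccccc3)c2c1=O
F5 | step 7 | dimethyl [5-(benzyloxy)-6,7,8-trimethoxy-2-(4-methoxyphenyl)-4-oxo-4H-chromen-3-yl]boronate | COB(OC)c1c(-c2ccc(OC)cc2)oc2c(OC)c(OC)c(OC)c(OCc3ccccc3)c2c1=O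
F6 | step 2 | 4,5,6-trimethoxybenzene-1,3-diol | COc1c(O)cc(O)c(OC)c1OC
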